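## Analysis of the target

Marchantin G (22) is a macrocyclic bis(bibenzyl). Four benzene rings are tied into one 18-membered ring by two diaryl ether oxygens, one CH2–CH2 bridge and one C(=O)–CH2 bridge.

- Ring A is a para-phenylene carrying the ether oxygen to ring D and the ethylene bridge to ring B.
- Ring B is 1,2,3-substituted: ethylene bridge, ether oxygen to ring C, free OH.
- Ring C is a meta-phenylene carrying that ether oxygen and the CH2 of the keto bridge.
- Ring D carries the ketone carbon and three adjacent oxygens: the ring A ether oxygen, a central OH para to the ketone carbon, and an outer OH.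

There is no stereogenic centre, and the cyclophane is taken to be conformationally mobile, so no configuration has to be set. The sensitive parts are the ring D catechol and the ring B aryloxyphenol, both easily oxidised, and the deoxybenzoin unit with its doubly benzylic, enolisable CH2.

The synthesis is hard for four reasons: an 18-membered cyclophane must be closed, ring D needs four substituents placed with full regiocontrol, the ring B–O–ring C ether is flanked on both sides, and only one of four benzylic carbons may be oxidised.

The strategy rests on one pattern. The ring A oxygen sits on the ring D carbon ortho to the central hydroxyl, and that hydroxyl is para to the bridge carbon. Ring A is likewise oxygenated para to an alkyl chain. This is the bond an oxidised 4-alkylphenol forms with the oxygen of a second 4-alkylphenol. The other ortho carbon of ring D also bears oxygen, so a substituent left there by the coupling can become the outer OH.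

## Retrosynthetic reasoning

**22 to 21.** The last operation only uncovers hydroxyl groups. The ring D catechol and the ring B phenol would not survive the oxidative steps, so both are carried as methyl ethers. The two O–CH3 bonds are cut in one final ether cleavage.

**21 to 18.** The carbonyl oxygen is removed retrosynthetically. The ketone carbon is the only benzylic carbon para to a free phenol, so it can be oxidised selectively through quinone methide 19 and alcohol 20. The macrocycle can therefore be built as a plain bis(bibenzyl), with no carbonyl to protect during ring closure.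

**18 to 17 to 16.** The outer methoxy group of ring D is traced back to a bromine (C–O for C–Br) and the two ring A hydrogens to chlorines. These halogens are not ballast: they are the control elements of the ring closure, and the bromine that survives it sits on the carbon that needs oxygen.

**16 to 14 (key disconnection).** The bond between the ring A oxygen and the ring D carbon is cut. This is the one bond of the macrocycle that phenol oxidation can make, and cutting it turns 16 into the open bisphenol 14, which contains only one diaryl ether and two saturated bridges. The forward reaction must oxidise one phenol terminus, keep the other as a nucleophile, direct attack to an ortho carbon, and close the ring rather than extend a chain.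

**14 to 13 to 9 + 12.** The bridge between ring C and ring D is cut at an olefin. A Wittig reaction between aldehyde 9 and phosphonium salt 12 gives 13, and both stilbene double bonds are then saturated by a transfer hydrogenation that spares aryl halides. Salt 12 comes in two steps from aldehyde 10 through alcohol 11.

**9 to 7 to 3 + 6.** The bridge between ring B and ring A is cut the same way. The ring C carbon is held as a nitrile during this first olefination and becomes the aldehyde of 9 afterwards by partial reduction through aldimine 8. A core with two free formyl groups would give no handle for adding ring A and ring D separately. Salt 6 comes from aldehyde 4 through alcohol 5.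

**3 to 1 + 2.** The crowded ether between rings B and C is cut at the ring B carbon. In fluoroaldehyde 1 that carbon is activated by the ortho formyl group, so phenol 2 can displace fluoride. This avoids arylating a 2,6-disubstituted phenol.

## Alternatives that were turned down

**Alternative 1: ring B by cycloaddition.**
- Disconnection: two C–C bonds of ring B. 3-Methoxy-2-pyrone A2 and the aryl alkynyl ether A3 (3-chlorophenoxy on one alkyne carbon, the ring A ethyl chain on the other) would undergo Diels–Alder addition and decarboxylative aromatisation to the ring B–C diaryl ether A1.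
- For it: the 1,2,3-pattern of ring B arises in one step with the hindered ether already in place. The regiochemistry follows from polarity, since the nucleophilic alkyne carbon remote from oxygen bonds to C-6 of A2. No activating group is needed on ring B; on this point it is as strong as, or stronger than, step 1 of the chosen route.
- Against: the problem it solves is cheap here, because one SNAr step gives the same ether linkage in 3. A3 is an acid-sensitive ynol ether that takes several steps to make. Both partners are electron-rich, so the cycloaddition needs forcing. A1 still lacks ring D, the keto bridge and the macrocycle, and the aryl chloride on ring C must be converted into a two-carbon bridge.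
- Comparison: the risk of ring closure is only postponed. The chosen key step closes the 18-membered ring and sets the oxygen pattern of ring D in the same operation.

**Alternative 2: para-Fries ring contraction of a macrolactone.**
- Disconnection: the aryl–C(=O) bond of ring D. The 18-membered aryl ester A5, with the arylacetyl group on the central oxygen of ring D, would rearrange under acid so that the acyl carbon moves to the para carbon, giving A4. A4 has the same structure as 21.
- For it: the ring is first closed by an ordinary esterification. The ketone arrives with its carbon, so no benzylic oxidation is needed. Both ortho positions of the ester oxygen are blocked, so only para migration is possible. On ketone installation this route is stronger than the chosen one.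
- Against: the Fries shift goes through a detached arylacetyl cation. That cation can lose CO to a benzyl cation, form a ketene, or acylate the other electron-rich rings (ring B para to its methoxy group) within the ring or between molecules. The acids needed also threaten the methyl and diaryl ethers. The para carbon must reach the acyl carbon across the ring, and nothing in A5 enforces that.
- Comparison: the last skeletal bond would be made by the least controllable step. The chosen route reaches the same compound 21 with the carbocycle already closed, and places the oxidation by a phenol-directed reaction.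

**Alternative 3: SNAr macrocyclisation at the ring B–C ether.**
- Disconnection: the ring C carbon–oxygen bond. The ring B phenoxide of the seco compound A7 would displace fluoride from the 3-fluoro-4-nitrophenyl ring C through a Meisenheimer adduct, giving the nitro macrocycle A6 with the ketone masked as a ketal.
- For it: nitro-activated SNAr is probably the most dependable way to close a diaryl ether macrocycle, and it tolerates a hindered phenoxide. As a ring closure it is likely more predictable than the anodic coupling. The ketone is in place from the start.
- Against: the nitro group has no counterpart in ring C and must be removed afterwards by reduction, diazotisation and reduction. The CH2 para to the nitro group is acidic under the basic cyclisation conditions. The ring A–ring D ether and the ketal-protected deoxybenzoin must be assembled beforehand, with a regiochemical problem on the trioxygenated ring D. Three methyl ethers must be cleaved at the end.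
- Comparison: a more reliable closure is paid for with a longer seco synthesis and a traceless activator. In the chosen route the activators are used: the bromine becomes the outer hydroxyl of ring D and the chlorines leave in one hydrogenolysis.

Key step: step 10

## Route

Remark: 22 has no stereocentre. The Wittig steps give E/Z mixtures that are carried on as such, because both olefins are saturated in step 9.

Step 1
Reactants: 1 2-fluoro-3-methoxybenzaldehyde; 2 3-hydroxybenzonitrile
Product: 3 3-(2-formyl-6-methoxyphenoxy)benzonitrile
Conditions: K2CO3, DMF, 110 °C
Reagents that add atoms: none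
Why: Nucleophilic aromatic substitution (SNAr): the ortho formyl group stabilises the Meisenheimer adduct, so the phenoxide of 2 displaces fluoride at the flanked ring B carbon; the nitrile is inert and serves as the latent second aldehyde.

Step 2
Reactants: 4 3,5-dichloro-4-hydroxybenzaldehyde
Product: 5 2,6-dichloro-4-(hydroxymethyl)phenol
Conditions: NaBH4, MeOH, 0 °C; aq. NH4Cl
Reagents that add atoms: none
Why: Borohydride reduction of an aryl aldehyde; aryl chlorides and the phenol are untouched.

Step 3
Reactants: 5 2,6-dichloro-4-(hydroxymethyl)phenol
Product: 6 (3,5-dichloro-4-hydroxybenzyl)triphenylphosphonium bromide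
Conditions: PPh3·HBr, MeCN, reflux
Reagents that add atoms: triphenylphosphine hydrobromide, c1ccc(cc1)[PH+](c1ccccc1)c1ccccc1.[Br-]
Why: Direct phosphonium salt formation from a benzylic alcohol: protonation and loss of water give a para-hydroxybenzyl cation that triphenylphosphine captures, which avoids an unstable para-hydroxybenzyl bromide.

Step 4
Reactants: 3 3-(2-formyl-6-methoxyphenoxy)benzonitrile; 6 (3,5-dichloro-4-hydroxybenzyl)triphenylphosphonium bromide
Product: 7 3-[2-[2-(3,5-dichloro-4-hydroxyphenyl)ethenyl]-6-methoxyphenoxy]benzonitrile (E/Z mixture)
Conditions: 6, LiN(SiMe3)2 (2.2 equiv), THF, −78 to 0 °C; then 3, 0 °C to rt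
Reagents that add atoms: none
Why: Wittig olefination: the first equivalent of base makes the weakly basic dichlorophenoxide and the second the benzylic ylide, which adds to the aldehyde much faster than to the nitrile; the olefin geometry is irrelevant.

Step 5
Reactants: 7 3-[2-[2-(3,5-dichloro-4-hydroxyphenyl)ethenyl]-6-methoxyphenoxy]benzonitrile (E/Z mixture)
Product: 9 3-[2-[2-(3,5-dichloro-4-hydroxyphenyl)ethenyl]-6-methoxyphenoxy]benzaldehyde (E/Z mixture), via aldimine 8 (not isolated)
Conditions: i-Bu2AlH (3 equiv), CH2Cl2, −78 °C; then 1 M HCl, 0 °C
Reagents that add atoms: water, O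
Why: Partial reduction of an aryl nitrile: one hydride adds to give the aluminium-bound aldimine, which cannot be reduced further at low temperature and is hydrolysed to the aldehyde on acidic work-up; one equivalent of reagent is consumed by the phenol.

Step 6
Reactants: 10 3,5-dibromo-4-hydroxybenzaldehyde
Product: 11 2,6-dibromo-4-(hydroxymethyl)phenol
Conditions: NaBH4, MeOH, 0 °C; aq. NH4Cl
Reagents that add atoms: none
Why: Borohydride reduction of an aryl aldehyde; aryl bromides are untouched.

Step 7
Reactants: 11 2,6-dibromo-4-(hydroxymethyl)phenol
Product: 12 (3,5-dibromo-4-hydroxybenzyl)triphenylphosphonium bromide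
Conditions: PPh3·HBr, MeCN, reflux
Reagents that add atoms: triphenylphosphine hydrobromide, c1ccc(cc1)[PH+](c1ccccc1)c1ccccc1.[Br-]
Why: Same direct phosphonium salt formation from a para-hydroxybenzyl alcohol as in step 3.

Step 8
Reactants: 9 3-[2-[2-(3,5-dichloro-4-hydroxyphenyl)ethenyl]-6-methoxyphenoxy]benzaldehyde (E/Z mixture); 12 (3,5-dibromo-4-hydroxybenzyl)triphenylphosphonium bromide
Product: 13 2,6-dibromo-4-[2-[3-[2-[2-(3,5-dichloro-4-hydroxyphenyl)ethenyl]-6-methoxyphenoxy]phenyl]ethenyl]phenol (mixture of olefin isomers)
Conditions: 12, LiN(SiMe3)2 (2.2 equiv), THF, −78 to 0 °C; then 9 pre-treated with LiN(SiMe3)2 (1.05 equiv), 0 °C to rt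
Reagents that add atoms: none
Why: Second Wittig olefination: the phenol of 9 is deprotonated beforehand so that it does not quench the ylide, and its phenoxide is not conjugated with the ring C aldehyde, which therefore stays electrophilic.

Step 9
Reactants: 13 2,6-dibromo-4-[2-[3-[2-[2-(3,5-dichloro-4-hydroxyphenyl)ethenyl]-6-methoxyphenoxy]phenyl]ethenyl]phenol (mixture of olefin isomers)
Product: 14 2,6-dibromo-4-[2-[3-[2-[2-(3,5-dichloro-4-hydroxyphenyl)ethyl]-6-methoxyphenoxy]phenyl]ethyl]phenol
Conditions: TsNHNH2 (excess), NaOAc, DME/H2O, reflux
Reagents that add atoms: none
Why: Diimide reduction: diimide made in the flask transfers two hydrogens to each stilbene double bond in a concerted step and leaves the four aryl–halogen bonds alone, which catalytic hydrogenation would not.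

Step 10
Reactants: 14 2,6-dibromo-4-[2-[3-[2-[2-(3,5-dichloro-4-hydroxyphenyl)ethyl]-6-methoxyphenoxy]phenyl]ethyl]phenol
Product: 16 macrocyclic bromophenol (18-membered ring; ring D hydroxyl flanked by bromine and by the oxygen of the 3,5-dichlorinated ring A; ring B methoxy), via macrocyclic para-quinol methyl ether dienone 15 (not isolated)
Conditions: constant-current electrolysis (glassy-carbon anode, Pt cathode, undivided cell), LiClO4, MeOH, ca. 1 mM, rt; then Zn, AcOH, rt
Reagents that add atoms: none
Why: Two-electron anodic oxidation should take place at the ring D dibromophenol, which is expected to have the lower oxidation potential of the two phenols, and gives a phenoxonium ion whose para carbon is blocked by the alkyl chain. The un-oxidised ring A hydroxyl adds to a bromine-bearing ortho carbon, bromide leaves as methanol adds to the para carbon, and the oxidation level is stored in the para-quinol methyl ether 15. Zinc in acetic acid then transfers two electrons to the dienone, expels methoxide and restores the arene as 16, so the net change from 14 is loss of HBr. The closest known reaction type is the oxidative coupling of 2,6-dihalophenols, at an anode or with Tl(NO3)3, followed by zinc reduction, as used for isodityrosine-type and macrocyclic diaryl ethers. The 18-membered ring closes by intramolecular attack of a phenol oxygen on a cationic ring carbon; the two ends are joined only by a flexible chain, so high dilution and low current density are needed to favour closure over chain growth. No stereocentre is present in 16; the quaternary carbon of 15 is racemic and is lost on reduction. The step needs ring selectivity, site selectivity and chemoselectivity: bromine versus chlorine decides which phenol is oxidised and which is the nucleophile, halogen on every ortho carbon and the equivalence of the two ortho carbons of ring D allow only one constitution, and ring B has no free hydroxyl and is therefore harder to oxidise.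

Step 11
Reactants: 16 macrocyclic bromophenol
Product: 17 macrocyclic methoxyphenol (16 with the ring D bromine replaced by OCH3)
Conditions: NaOMe (excess), CuI (20 mol %), DMF/MeOH, 110 °C
Reagents that add atoms: sodium methoxide, [Na+].[O-]C
Why: Copper-catalysed Ullmann-type methoxylation of an ortho-bromophenoxide, the reaction type that converts 2,6-dibromo-4-alkylphenols into syringyl phenols; the two flanked aryl chlorides should react much more slowly than the bromide.

Step 12
Reactants: 17 macrocyclic methoxyphenol
Product: 18 macrocyclic phenol without halogen (ring A para-phenylene; ring D central OH, outer OCH3; ring B OCH3)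
Conditions: H2 (1 atm), Pd/C, Et3N, EtOAc/MeOH, rt
Reagents that add atoms: none
Why: Catalytic hydrodechlorination: both aryl C–Cl bonds are hydrogenolysed with amine as acid scavenger; diaryl ethers, methyl ethers and the saturated bridges are stable.

Step 13
Reactants: 18 macrocyclic phenol without halogen
Product: 21 marchantin G dimethyl ether (aryl ketone on ring D para to the free central OH), via quinone methide 19 (not isolated), via benzylic alcohol 20 (not isolated)
Conditions: DDQ (2.2 equiv), 1,4-dioxane/H2O, rt
Reagents that add atoms: water, O
Why: DDQ benzylic oxidation of a 4-alkylphenol: hydride abstraction gives the para-quinone methide 19, water adds to its exocyclic carbon to give 20, and a second hydride abstraction gives the para-hydroxyaryl ketone; the other three benzylic carbons have no free para or ortho hydroxyl and should not react.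

Step 14
Reactants: 21 marchantin G dimethyl ether
Product: 22 marchantin G
Conditions: BBr3 (excess), CH2Cl2, −78 °C to rt; then H2O
Reagents that add atoms: none
Why: Lewis-acid cleavage of the two aryl methyl ethers by BBr3 (bromide attacks the O-methyl carbon of the boron-complexed ether); diaryl ethers and the deoxybenzoin ketone are stable under these conditions.

## Compound list

1 | 2-fluoro-3-methoxybenzaldehyde | O=Cc1cccc(OC)c1F | starting material
2 | 3-hydroxybenzonitrile | N#Cc1cccc(O)c1 | starting material
3 | 3-(2-formyl-6-methoxyphenoxy)benzonitrile | O=Cc1cccc(OC)c1Oc1cccc(C#N)c1 | intermediate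
4 | 3,5-dichloro-4-hydroxybenzaldehyde | O=Cc1cc(Cl)c(O)c(Cl)c1 | starting material
5 | 2,6-dichloro-4-(hydroxymethyl)phenol | OCc1cc(Cl)c(O)c(Cl)c1 | intermediate
6 | (3,5-dichloro-4-hydroxybenzyl)triphenylphosphonium bromide | Oc1c(Cl)cc(C[P+](c2ccccc2)(c2ccccc2)c2ccccc2)cc1Cl.[Br-] | intermediate
7 | 3-[2-[2-(3,5-dichloro-4-hydroxyphenyl)ethenyl]-6-methoxyphenoxy]benzonitrile (E/Z mixture) | N#Cc1cccc(c1)Oc1c(OC)cccc1C=Cc1cc(Cl)c(O)c(Cl)c1 | intermediate
8 | aldimine of 9 (N–H imine, bound to aluminium until hydrolysis; E/Z mixture) | N=Cc1cccc(c1)Oc1c(OC)cccc1C=Cc1cc(Cl)c(O)c(Cl)c1 | intermediate (not isolated)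
9 | 3-[2-[2-(3,5-dichloro-4-hydroxyphenyl)ethenyl]-6-methoxyphenoxy]benzaldehyde (E/Z mixture) | O=Cc1cccc(c1)Oc1c(OC)cccc1C=Cc1cc(Cl)c(O)c(Cl)c1 | intermediate
10 | 3,5-dibromo-4-hydroxybenzaldehyde | O=Cc1cc(Br)c(O)c(Br)c1 | starting material
11 | 2,6-dibromo-4-(hydroxymethyl)phenol | OCc1cc(Br)c(O)c(Br)c1 | intermediate
12 | (3,5-dibromo-4-hydroxybenzyl)triphenylphosphonium bromide | Oc1c(Br)cc(C[P+](c2ccccc2)(c2ccccc2)c2ccccc2)cc1Br.[Br-] | intermediate
13 | 2,6-dibromo-4-[2-[3-[2-[2-(3,5-dichloro-4-hydroxyphenyl)ethenyl]-6-methoxyphenoxy]phenyl]ethenyl]phenol (mixture of olefin isomers) | Oc1c(Br)cc(cc1Br)C=Cc1cccc(c1)Oc1c(OC)cccc1C=Cc1cc(Cl)c(O)c(Cl)c1 | intermediate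
14 | 2,6-dibromo-4-[2-[3-[2-[2-(3,5-dichloro-4-hydroxyphenyl)ethyl]-6-methoxyphenoxy]phenyl]ethyl]phenol (open bisphenol) | Oc1c(Br)cc(cc1Br)CCc1cccc(c1)Oc1c(OC)cccc1CCc1cc(Cl)c(O)c(Cl)c1 | intermediate
15 | macrocyclic para-quinol methyl ether: ring D as a 6-bromo-4-methoxycyclohexa-2,5-dienone with the ring A oxygen on C-2 and the bridge to ring C on C-4 (racemic) | O=C1C(Br)=CC2(OC)C=C1Oc1c(Cl)cc(cc1Cl)CCc1cccc(OC)c1Oc1cccc(c1)CC2 | intermediate (not isolated)
16 | macrocyclic bromophenol (ring D: OH between Br and O–ring A; ring A 3,5-dichloro; ring B OCH3) | Oc1c(Br)cc2cc1Oc1c(Cl)cc(cc1Cl)CCc1cccc(OC)c1Oc1cccc(c1)CC2 | intermediate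
17 | macrocyclic methoxyphenol (as 16, OCH3 in place of Br) | Oc1c(OC)cc2cc1Oc1c(Cl)cc(cc1Cl)CCc1cccc(OC)c1Oc1cccc(c1)CC2 | intermediate
18 | macrocyclic phenol without halogen (as 17, H in place of both Cl) | Oc1c(OC)cc2cc1Oc1ccc(cc1)CCc1cccc(OC)c1Oc1cccc(c1)CC2 | intermediate
19 | para-quinone methide of 18 (exocyclic C=CH towards ring C) | O=C1C(OC)=CC2=CCc3cccc(c3)Oc3c(OC)cccc3CCc3ccc(cc3)OC1=C2 | intermediate (not isolated)
20 | benzylic alcohol of 18 (CH(OH) on ring D, racemic) | Oc1c(OC)cc2cc1Oc1ccc(cc1)CCc1cccc(OC)c1Oc1cccc(c1)CC2O | intermediate (not isolated)
21 | marchantin G dimethyl ether (ring B OCH3, ring D outer OCH3, central OH free) | O=C1Cc2cccc(c2)Oc2c(OC)cccc2CCc2ccc(cc2)Oc2cc1cc(OC)c2O | intermediate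
22 | marchantin G | O=C1Cc2cccc(c2)Oc2c(O)cccc2CCc2ccc(cc2)Oc2cc1cc(O)c2O | target

## Step count and risks

Total: 14 steps. Longest linear sequence: 11 steps, from 4 through steps 2, 3, 4, 5, 8, 9, 10, 11, 12, 13 and 14.

**Step 10 (key step).** The oxidised ring D end may be captured by methanol alone, or by a second molecule, before the ring A hydroxyl reaches it, because closure of an 18-membered ring is slow. The phenoxonium ion may also lose a benzylic proton, and ring B may be oxidised at the potential required. Tl(NO3)3 in place of the anode would be tried first within the step. The fallback closes the same C–O bond by an intramolecular Ullmann ether synthesis; it sets out from 3 and returns at 18.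
- Wittig reaction of 3 with commercial (4-hydroxybenzyl)triphenylphosphonium bromide (LiN(SiMe3)2, THF) would give 3-[2-[2-(4-hydroxyphenyl)ethenyl]-6-methoxyphenoxy]benzonitrile F1.
- Reduction with i-Bu2AlH and acidic work-up would give 3-[2-[2-(4-hydroxyphenyl)ethenyl]-6-methoxyphenoxy]benzaldehyde F2.
- 5-Bromovanillin would be benzylated (BnBr, K2CO3) to 4-benzyloxy-3-bromo-5-methoxybenzaldehyde F3, reduced (NaBH4) to (4-benzyloxy-3-bromo-5-methoxyphenyl)methanol F4, and converted with PPh3·HBr into (4-benzyloxy-3-bromo-5-methoxybenzyl)triphenylphosphonium bromide F5.
- Wittig coupling of F2 with F5 would give the bis-stilbene F6, and diimide reduction the saturated bromo phenol F7.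
- CuI, N,N-dimethylglycine and Cs2CO3 in dioxane at high dilution would join the ring A phenoxide to the ring D carbon bearing bromine and give the macrocyclic benzyl ether F8.
- Hydrogenolysis of F8 (H2, Pd/C) gives 18 with the outer methoxy group already in place, so steps 11 and 12 are not needed.

**Step 13.** The quinone methide 19 may lose the neighbouring benzylic proton and end as a macrocyclic stilbene instead of taking up water, and the electron-rich ring D may be oxidised further once DDQ is in excess. The fallback separates the two oxidation events and replaces hydride abstraction; it sets out from 18 and returns at 21. Ag2O in CH2Cl2 would generate 19 under neutral conditions, dilute aqueous acid in THF would add water, and benzylic alcohol 20 would be isolated. MnO2 in CH2Cl2 would then oxidise 20 to 21.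

**Step 11.** The bromide may be lost by reduction instead of exchange, the exchange may stall because the aryl bromide is an electron-rich phenoxide, and the chlorides may begin to react at the temperature needed. The fallback masks the phenol and brings in oxygen through boron; it sets out from 16 and returns at 18.
- Benzylation (BnBr, K2CO3, DMF) would give the macrocyclic benzyl ether bromide F9.
- Bromine–lithium exchange (n-BuLi, THF, −78 °C), B(OMe)3 and oxidation with H2O2/NaOH would give the macrocyclic phenol F10.
- Methylation (MeI, K2CO3) would give the benzyl methyl diether F11.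
- The conditions of step 12 (H2, Pd/C, Et3N) would remove the benzyl group and both chlorines to give 18.

**Step 8 (the same concern applies to step 4).** Ylide formation from the phenoxide–phosphonium zwitterion may be incomplete or the salt may stay undissolved, the zwitterion may fragment to a quinone methide and PPh3, and proton transfer from any free phenol would quench the ylide. The fallback forms the olefin by a Heck reaction; it sets out from 9 and returns at 13.
- Methylenation of 9 (Ph3P=CH2 from MePPh3Br and KOt-Bu, excess) would give the styrene F12.
- Para-iodination of 2,6-dibromophenol (I2, NaHCO3) would give 2,6-dibromo-4-iodophenol F13.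
- Heck coupling of F12 with F13 (Pd(OAc)2, n-Bu4NCl, NaHCO3, DMF, 70 °C) should take place at the C–I bond only and give 13 with an E double bond at the new bridge.

## Further compounds

F1 | step 10 | 3-[2-[2-(4-hydroxyphenyl)ethenyl]-6-methoxyphenoxy]benzonitrile (E/Z mixture) | N#Cc1cccc(c1)Oc1c(OC)cccc1C=Cc1ccc(O)cc1
F2 | step 10 | 3-[2-[2-(4-hydroxyphenyl)ethenyl]-6-methoxyphenoxy]benzaldehyde (E/Z mixture) | O=Cc1cccc(c1)Oc1c(OC)cccc1C=Cc1ccc(O)cc1
F3 | step 10 | 4-benzyloxy-3-bromo-5-methoxybenzaldehyde | O=Cc1cc(Br)c(OCc2ccccc2)c(OC)c1
F4 | step 10 | (4-benzyloxy-3-bromo-5-methoxyphenyl)methanol | OCc1cc(Br)c(OCc2ccccc2)c(OC)c1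
F5 | step 10 | (4-benzyloxy-3-bromo-5-methoxybenzyl)triphenylphosphonium bromide | COc1cc(C[P+](c2ccccc2)(c2ccccc2)c2ccccc2)cc(Br)c1OCc1ccccc1.[Br-]
F6 | step 10 | bis-stilbene with ring A phenol and ring D benzyloxy bromide (mixture of olefin isomers) | COc1cc(C=Cc2cccc(c2)Oc2c(OC)cccc2C=Cc2ccc(O)cc2)cc(Br)c1OCc1ccccc1
F7 | step 10 | saturated bromo phenol (seco compound for the Ullmann closure) | COc1cc(CCc2cccc(c2)Oc2c(OC)cccc2CCc2ccc(O)cc2)cc(Br)c1OCc1ccccc1
F8 | step 10 | macrocyclic benzyl ether (O-benzyl derivative of 18) | COc1cc2cc(c1OCc1ccccc1)Oc1ccc(cc1)CCc1cccc(OC)c1Oc1cccc(c1)CC2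
F0 | step 13 | none | none
F9 | step 11 | macrocyclic benzyl ether bromide (O-benzyl derivative of 16) | Brc1cc2cc(c1OCc1ccccc1)Oc1c(Cl)cc(cc1Cl)CCc1cccc(OC)c1Oc1cccc(c1)CC2
F10 | step 11 | macrocyclic phenol (F9 with OH in place of Br) | Oc1cc2cc(c1OCc1ccccc1)Oc1c(Cl)cc(cc1Cl)CCc1cccc(OC)c1Oc1cccc(c1)CC2
F11 | step 11 | macrocyclic benzyl methyl diether (O-benzyl derivative of 17) | COc1cc2cc(c1OCc1ccccc1)Oc1c(Cl)cc(cc1Cl)CCc1cccc(OC)c1Oc1cccc(c1)CC2
F12 | step 8 | 2,6-dichloro-4-[2-[2-(3-ethenylphenoxy)-3-methoxyphenyl]ethenyl]phenol (E/Z mixture) | C=Cc1cccc(c1)Oc1c(OC)cccc1C=Cc1cc(Cl)c(O)c(Cl)c1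
F13 | step 8 | 2,6-dibromo-4-iodophenol | Oc1c(Br)cc(I)cc1Br
A1 | alternative 1 | 1-chloro-3-[2-methoxy-6-[2-(4-triisopropylsilyloxyphenyl)ethyl]phenoxy]benzene | Clc1cccc(c1)Oc1c(OC)cccc1CCc1ccc(O[Si](C(C)C)(C(C)C)C(C)C)cc1
A2 | alternative 1 | 3-methoxy-2-pyrone | COc1cccoc1=O
A3 | alternative 1 | 3-chlorophenyl 4-(4-triisopropylsilyloxyphenyl)but-1-ynyl ether | Clc1cccc(c1)OC#CCCc1ccc(O[Si](C(C)C)(C(C)C)C(C)C)cc1
A4 | alternative 2 | marchantin G dimethyl ether (same structure as 21) | O=C1Cc2cccc(c2)Oc2c(OC)cccc2CCc2ccc(cc2)Oc2cc1cc(OC)c2O
A5 | alternative 2 | 18-membered aryl ester macrolactone (arylacetyl group on the central oxygen of ring D) | O=C1Cc2cccc(c2)Oc2c(OC)cccc2CCc2ccc(cc2)Oc2cccc(OC)c2O1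
A6 | alternative 3 | 18-membered nitro diaryl ether with ketal-masked ketone | [O-][N+](=O)c1ccc2cc1Oc1c(OC)cccc1CCc1ccc(cc1)Oc1cc(cc(OC)c1OC)C1(OCCO1)C2
A7 | alternative 3 | open-chain ring B phenol with 3-fluoro-4-nitrophenyl ring C and ketal-masked ketone | Oc1c(OC)cccc1CCc1ccc(cc1)Oc1cc(cc(OC)c1OC)C1(OCCO1)Cc1ccc([N+]([O-])=O)c(F)c1
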